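**Retrosynthetic overview**
- Numbering: bicyclo[3.3.1]nonane with C1 = prenylated bridgehead next to C8(Me)2, C3 = aroyl carbon, C5 = bridgehead with the C10 side chain, C7 = prenylated CH, C9 = bridging C=O; ring A = C1-C2-C3-C4-C5-C9, ring B = C1-C8-C7-C6-C5-C9.
- Target ⇐ desilylation ⇐ Wittig/oxidation of a C7 2-hydroxyethyl triketone ⇐ tandem double Claisen closure of a monocyclic oxepanone thioester: C1 (γ-carbon of an aryl 1,3-diketone dianion) acylates on the thioester (C1–C9), then C3 acylates on the lactone (C3–C4).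
- Enabling feature: C5 carries both carbonyl carbons C4 and C9 (a quaternary malonyl carbon) and C1/C3 are the two α-carbons of the C2 ketone, so ring A is a malonyl + acylacetone union; holding the C4 carboxyl as a temporary seven-membered lactone to the C7 arm fixes the 7-endo relation.
- Key precursor ⇐ C3 aroylation, C5 alkylation with a limonene-derived iodide, C-thioacylation of a 5-substituted oxepan-2-one ⇐ cross-metathesis ⇐ enantioselective Baeyer–Villiger desymmetrisation of a 4-substituted cyclohexanone ⇐ allylation and conjugate addition of a cyclohexyl Grignard reagent to mesityl oxide.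
- Ring order: temporary oxepanone (step 10), then ring B and ring A, in that order, inside step 15, which also consumes the lactone.

Key step: step 15

Remark: the target is treated as one tautomer of an equilibrating enolised 2-aroyl-1,3-diketone; the carbon that becomes C1 is carried as both epimers until it is enolised, and the ligand antipode in step 10 is the one that gives the 5S lactone.

Step 1
Reactants: 1 (4R)-limonene 1,2-oxide (cis/trans mixture)
Product: 2 (3R)-6-oxo-3-(prop-1-en-2-yl)heptanal
Conditions: H5IO6 (1.1 equiv), THF/H2O, 0 °C to rt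
Reagents that add atoms: water (O)
Why: Periodic acid should open the epoxide and cleave the resulting 1,2-diol (glycol cleavage) without touching the isopropenyl-bearing stereocentre taken from limonene.

Step 2
Reactants: 2 (3R)-6-oxo-3-(prop-1-en-2-yl)heptanal
Product: 3 (3R)-6-oxo-3-(prop-1-en-2-yl)heptanoic acid
Conditions: NaClO2, NaH2PO4, 2-methylbut-2-ene, t-BuOH/H2O, 0 °C to rt
Reagents that add atoms: sodium chlorite ([Na+].[O-]Cl=O)
Why: Pinnick oxidation should convert only the aldehyde, the alkene scavenger protecting the isopropenyl group from HOCl.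

Step 3
Reactants: 3 (3R)-6-oxo-3-(prop-1-en-2-yl)heptanoic acid
Product: 4 (3R)-6-methyl-3-(prop-1-en-2-yl)hept-6-enoic acid
Conditions: Ph3PCH3Br (2.5 equiv), KOt-Bu (2.5 equiv), THF, 0 °C to rt; then 1 M HCl
Reagents that add atoms: methyltriphenylphosphonium bromide (C[P+](c1ccccc1)(c1ccccc1)c1ccccc1.[Br-])
Why: Wittig methylenation of the ketone should proceed on the carboxylate salt, the stereocentre being remote from any acidic position.

Step 4
Reactants: 4 (3R)-6-methyl-3-(prop-1-en-2-yl)hept-6-enoic acid
Product: 6 (3S)-3-(iodomethyl)-2,6-dimethylhepta-1,6-diene, via Barton ester 5 (not isolated)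
Conditions: 1-hydroxypyridine-2(1H)-thione, DCC, DMAP (cat.), CH2Cl2, 0 °C, dark; then CHI3, benzene, hν (tungsten lamp), rt
Reagents that add atoms: iodoform (IC(I)I)
Why: Barton decarboxylative iodination should give the primary radical, which iodoform traps faster than it can cyclise onto the distal alkene; the stereocentre is not a radical site and keeps its configuration.

Step 5
Reactants: 7 3,4-dihydroxybenzoic acid
Product: 9 3,4-bis(triisopropylsilyloxy)benzoic acid, via silyl ester 8 (not isolated)
Conditions: TIPSCl (3.3 equiv), imidazole, DMF, rt; then AcOH/THF/H2O, rt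
Reagents that add atoms: chlorotri(propan-2-yl)silane (CC(C)[Si](Cl)(C(C)C)C(C)C)
Why: Exhaustive silylation followed by selective hydrolysis of the labile silyl ester should leave the two robust aryl silyl ethers.

Step 6
Reactants: 9 3,4-bis(triisopropylsilyloxy)benzoic acid
Product: 10 1-[3,4-bis(triisopropylsilyloxy)benzoyl]-1H-benzotriazole
Conditions: 1H-benzotriazole, DCC, CH2Cl2, 0 °C to rt
Reagents that add atoms: 1H-benzotriazole (c1ccc2[nH]nnc2c1)
Why: Carbodiimide coupling should give the N-acylbenzotriazole, a neutral C-acylating agent for ketone enolates.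

Step 7
Reactants: 11 8-bromo-1,4-dioxaspiro[4.5]decane; 12 mesityl oxide
Product: 14 trimethylsilyl enol ether of 4-(1,4-dioxaspiro[4.5]decan-8-yl)-4-methylpentan-2-one (E/Z mixture), via Grignard reagent 13 (not isolated)
Conditions: Mg, THF, 40 °C; then 12, CuBr·SMe2 (10 mol%), TMSCl, DMPU, THF, −78 to −40 °C; Et3N, pentane
Reagents that add atoms: chlorotrimethylsilane (C[Si](C)(C)Cl)
Why: TMSCl-accelerated, CuBr·SMe2-catalysed conjugate addition of the secondary Grignard reagent to the β,β-disubstituted enone should build the quaternary C8 and trap the enolate regiospecifically as its silyl enol ether.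

Step 8
Reactants: 14 trimethylsilyl enol ether
Product: 15 3-[2-(1,4-dioxaspiro[4.5]decan-8-yl)propan-2-yl]hex-5-en-2-one (racemic)
Conditions: Pd2(dba)3·CHCl3 (2.5 mol%), dppe (5 mol%), allyl methyl carbonate, THF, 65 °C
Reagents that add atoms: allyl methyl carbonate (C=CCOC(=O)OC)
Why: Tsuji–Trost-type allylation of a silyl enol ether with an allyl carbonate under zerovalent palladium should allylate only the enol ether carbon (the future C1); the new centre is racemic and is enolised away in steps 14 and 15.

Step 9
Reactants: 15 allylated ketal ketone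
Product: 16 4-(3-acetyl-2-methylhex-5-en-2-yl)cyclohexan-1-one (racemic)
Conditions: 1 M HCl, THF, rt
Reagents that add atoms: water (O)
Why: Acid-catalysed ketal hydrolysis should free the ring ketone without affecting the terminal alkene.

Step 10
Reactants: 16 4-(3-acetyl-2-methylhex-5-en-2-yl)cyclohexan-1-one
Product: 17 (5S)-5-(3-acetyl-2-methylhex-5-en-2-yl)oxepan-2-one
Conditions: Sc(OTf)3 (5 mol%), chiral N,N′-dioxide ligand (5 mol%), m-CPBA (1.1 equiv), EtOAc, −20 °C
Reagents that add atoms: 3-chloroperoxybenzoic acid (OOC(=O)c1cccc(Cl)c1)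
Why: Catalytic enantioselective Baeyer–Villiger desymmetrisation of the prochiral 4-substituted cyclohexanone, in which the chiral Sc(OTf)3 complex selects one of the two enantiotopic migrating methylene groups and so sets the future C7; the hindered acyclic ketone and the monosubstituted alkene should react much more slowly.

Step 11
Reactants: 17 (5S)-5-(3-acetyl-2-methylhex-5-en-2-yl)oxepan-2-one
Product: 18 (5S)-5-(3-acetyl-2,6-dimethylhept-5-en-2-yl)oxepan-2-one
Conditions: second-generation Grubbs catalyst (5 mol%), 2-methylbut-2-ene (excess), CH2Cl2, 40 °C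
Reagents that add atoms: 2-methylbut-2-ene (CC=C(C)C)
Why: Olefin cross-metathesis should turn the allyl group into the prenyl group after the peracid step, while no other alkene is yet present.

Step 12
Reactants: 18 (5S)-5-(3-acetyl-2,6-dimethylhept-5-en-2-yl)oxepan-2-one
Product: 21 S-ethyl (5S)-5-(3-acetyl-2,6-dimethylhept-5-en-2-yl)-2-oxooxepane-3-carbothioate (epimers at C3), via silyl enol ether 19 (not isolated), via lithium lactone enolate 20 (not isolated)
Conditions: TMSOTf, Et3N, CH2Cl2, 0 °C; concentrate, pentane filtration; LDA (LiN(i-Pr)2, 2.1 equiv), THF, −78 °C; EtSC(O)Cl (1.05 equiv); then 1 M HCl, THF, 0 °C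
Reagents that add atoms: S-ethyl carbonochloridothioate (CCSC(=O)Cl)
Why: Soft enolisation should mask only the ketone as its silyl enol ether, so that LDA deprotonates the lactone alone and the enolate is C-acylated by the chlorothioformate (Claisen-type acylation, the second equivalent of base taking up the acidic product proton); dilute acid then returns the ketone, and the new centre is enolisable and not controlled.

Step 13
Reactants: 21 lactone thioester; 6 (3S)-3-(iodomethyl)-2,6-dimethylhepta-1,6-diene
Product: 22 S-ethyl (3R,5S)-5-(3-acetyl-2,6-dimethylhept-5-en-2-yl)-3-[(2R)-5-methyl-2-(prop-1-en-2-yl)hex-5-en-1-yl]-2-oxooxepane-3-carbothioate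
Conditions: Cs2CO3 (1.5 equiv), DMF, rt to 40 °C
Reagents that add atoms: none
Why: Cs2CO3 should form only the doubly stabilised lactone–thioester enolate, and SN2 alkylation should occur on the enolate face trans to the pseudo-equatorial C5 substituent (axial-type alkylation, as for 4-substituted 2-alkoxycarbonylcyclohexanone enolates), which sets the quaternary carbon as 3R with the thioester cis to the C5 substituent.

Step 14
Reactants: 22 quaternary lactone thioester methyl ketone; 10 1-[3,4-bis(triisopropylsilyloxy)benzoyl]-1H-benzotriazole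
Product: 23 aryl 1,3-diketone of the (3R,5S)-oxepanone thioester
Conditions: LiN(SiMe3)2 (2.2 equiv), THF, −78 °C; then 10, −78 to −40 °C; aq. NH4Cl
Reagents that add atoms: none
Why: The amide base should give the kinetic methyl-side enolate of the only enolisable carbonyl group, which is C-acylated by the N-acylbenzotriazole (crossed Claisen acylation), the second equivalent of base storing the product as its diketone enolate.

Step 15
Reactants: 23 aryl 1,3-diketone of the (3R,5S)-oxepanone thioester
Product: 26 bis-silylated 7-endo-(2-hydroxyethyl) bicyclo[3.3.1]nonane triketone (configuration as in 29), via diketone dianion 24 (not isolated), via bridged keto-lactone enolate 25 (not isolated)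
Conditions: LDA (2.4 equiv), THF, −78 to 0 °C; aq. NH4Cl, pH 4 buffer
Reagents that add atoms: none
Why: LDA should deprotonate C3 and then the C1 methine to give dianion 24, whose γ-carbon C1 acylates on the thioester (Dieckmann-type γ-acylation of a diketone dianion, 6-exo-trig, chair transition state with the lactone as a diaxial C5/C7 bridge), closing ring B and forming C1–C9 with loss of ethanethiolate; in the bridged keto-lactone 25 the diketone enolate carbon C3 lies 1,3-diaxial to the lactone carbonyl and acylates on it (intramolecular Claisen C-acylation, 6-exo-trig), closing ring A, forming C3–C4 and releasing the C7 2-oxidoethyl arm, and deprotonation of the triketone should make the sequence irreversible. The closest known reaction types are the γ-acylation of 1,3-diketone dianions by esters, the Dieckmann condensation, and the Claisen cyclisation of diketo esters to 2-acylcyclohexane-1,3-diones (acylphloroglucinol-type polyketide cyclisation). The new stereocentre C1 is set by the existing ones: C5 and C7 are held cis by the lactone, the prenyl methylene should take the equatorial site of the chair, and only the epimer with C2 axial (cis to C4) can close ring A. The 7-endo relation needs no facial choice, because the carbonyl that becomes C4 is already joined covalently to the C7 arm and the C5 configuration from step 13 decides which acyl group becomes C9. The step needs C1 to attack the thioester and not the lactone carbonyl across the ring, which would lead to the C7 epimer: the thioester is the more electrophilic acyl group and is reached through a chair, the lactone only through a boat-like bicyclo[3.2.2] transition state, and no alkoxide is released before ring B is closed, so the tether cannot be scrambled by transesterification.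

Step 16
Reactants: 26 bis-silylated 7-(2-hydroxyethyl) triketone
Product: 27 bis-silylated 7-(2-oxoethyl) triketone
Conditions: Pr4N[RuO4] (5 mol%), NMO (1.5 equiv), 4 Å MS, CH2Cl2, rt
Reagents that add atoms: none
Why: Ley–Griffith oxidation should convert the primary alcohol under neutral conditions, the enolised triketone being held as its ammonium salt and the alkenes left untouched.

Step 17
Reactants: 27 bis-silylated 7-(2-oxoethyl) triketone
Product: 28 bis(triisopropylsilyl) ether of the target
Conditions: i-PrPPh3I (3.5 equiv), n-BuLi (3.4 equiv), THF, −78 to 0 °C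
Reagents that add atoms: isopropyltriphenylphosphonium iodide (CC(C)[P+](c1ccccc1)(c1ccccc1)c1ccccc1.[I-])
Why: Wittig olefination with the non-stabilised isopropylidene ylide should complete the C7 prenyl group, the first equivalent only deprotonating the acidic enol, whose enolate is inert.

Step 18
Reactants: 28 bis(triisopropylsilyl) ether of the target
Product: 29 target (CNP0139652.2)
Conditions: Bu4NF (2.5 equiv), AcOH (2.5 equiv), THF, 0 °C
Reagents that add atoms: none
Why: Buffered fluoride cleavage of the two aryl silyl ethers avoids both strong base and the strong acid that would cyclise the enol onto a prenyl group.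

**Compound list**
1 | (4R)-limonene 1,2-oxide, cis/trans mixture | CC(=C)[C@@H]1CCC2(C)OC2C1 | starting material
2 | (3R)-6-oxo-3-(prop-1-en-2-yl)heptanal | CC(=O)CC[C@H](CC=O)C(C)=C | intermediate
3 | (3R)-6-oxo-3-(prop-1-en-2-yl)heptanoic acid | CC(=O)CC[C@H](CC(=O)O)C(C)=C | intermediate
4 | (3R)-6-methyl-3-(prop-1-en-2-yl)hept-6-enoic acid | C=C(C)CC[C@H](CC(=O)O)C(C)=C | intermediate
5 | 2-thioxopyridin-1(2H)-yl (3R)-6-methyl-3-(prop-1-en-2-yl)hept-6-enoate (Barton ester) | C=C(C)CC[C@H](CC(=O)On1ccccc1=S)C(C)=C | intermediate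
6 | (3S)-3-(iodomethyl)-2,6-dimethylhepta-1,6-diene | C=C(C)CC[C@H](CI)C(C)=C | intermediate
7 | 3,4-dihydroxybenzoic acid | OC(=O)c1ccc(O)c(O)c1 | starting material
8 | triisopropylsilyl 3,4-bis(triisopropylsilyloxy)benzoate | CC(C)[Si](OC(=O)c1ccc(O[Si](C(C)C)(C(C)C)C(C)C)c(O[Si](C(C)C)(C(C)C)C(C)C)c1)(C(C)C)C(C)C | intermediate
9 | 3,4-bis(triisopropylsilyloxy)benzoic acid | OC(=O)c1ccc(O[Si](C(C)C)(C(C)C)C(C)C)c(O[Si](C(C)C)(C(C)C)C(C)C)c1 | intermediate
10 | 1-[3,4-bis(triisopropylsilyloxy)benzoyl]-1H-benzotriazole | O=C(c1ccc(O[Si](C(C)C)(C(C)C)C(C)C)c(O[Si](C(C)C)(C(C)C)C(C)C)c1)n1nnc2ccccc21 | intermediate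
11 | 8-bromo-1,4-dioxaspiro[4.5]decane | BrC1CCC2(CC1)OCCO2 | starting material
12 | mesityl oxide (4-methylpent-3-en-2-one) | CC(=O)C=C(C)C | starting material
13 | (1,4-dioxaspiro[4.5]decan-8-yl)magnesium bromide | Br[Mg]C1CCC2(CC1)OCCO2 | intermediate
14 | {[4-(1,4-dioxaspiro[4.5]decan-8-yl)-4-methylpent-2-en-2-yl]oxy}trimethylsilane, E/Z mixture | CC(O[Si](C)(C)C)=CC(C)(C)C1CCC2(CC1)OCCO2 | intermediate
15 | 3-[2-(1,4-dioxaspiro[4.5]decan-8-yl)propan-2-yl]hex-5-en-2-one, racemic | CC(=O)C(CC=C)C(C)(C)C1CCC2(CC1)OCCO2 | intermediate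
16 | 4-(3-acetyl-2-methylhex-5-en-2-yl)cyclohexan-1-one, racemic | CC(=O)C(CC=C)C(C)(C)C1CCC(=O)CC1 | intermediate
17 | (5S)-5-(3-acetyl-2-methylhex-5-en-2-yl)oxepan-2-one, both epimers at the acetyl-bearing carbon | CC(=O)C(CC=C)C(C)(C)[C@H]1CCC(=O)OCC1 | intermediate
18 | (5S)-5-(3-acetyl-2,6-dimethylhept-5-en-2-yl)oxepan-2-one | CC(=O)C(CC=C(C)C)C(C)(C)[C@H]1CCC(=O)OCC1 | intermediate
19 | (5S)-5-{2,6-dimethyl-3-[1-(trimethylsilyloxy)ethenyl]hept-5-en-2-yl}oxepan-2-one | C=C(O[Si](C)(C)C)C(CC=C(C)C)C(C)(C)[C@H]1CCC(=O)OCC1 | intermediate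
20 | lithium lactone enolate of 19 | C=C(O[Si](C)(C)C)C(CC=C(C)C)C(C)(C)[C@H]1CC=C(O[Li])OCC1 | intermediate
21 | S-ethyl (5S)-5-(3-acetyl-2,6-dimethylhept-5-en-2-yl)-2-oxooxepane-3-carbothioate, epimers at C3 | CC(=O)C(CC=C(C)C)C(C)(C)[C@H]1CC(C(=O)SCC)C(=O)OCC1 | intermediate
22 | S-ethyl (3R,5S)-5-(3-acetyl-2,6-dimethylhept-5-en-2-yl)-3-[(2R)-5-methyl-2-(prop-1-en-2-yl)hex-5-en-1-yl]-2-oxooxepane-3-carbothioate | C=C(C)CC[C@H](C[C@]1(C(=O)SCC)C(=O)OCC[C@H](C1)C(C)(C)C(CC=C(C)C)C(C)=O)C(=C)C | intermediate
23 | S-ethyl (3R,5S)-5-{3-[3-(3,4-bis(triisopropylsilyloxy)phenyl)-3-oxopropanoyl]-2,6-dimethylhept-5-en-2-yl}-3-[(2R)-5-methyl-2-(prop-1-en-2-yl)hex-5-en-1-yl]-2-oxooxepane-3-carbothioate | C=C(C)CC[C@H](C[C@]1(C(=O)SCC)C(=O)OCC[C@H](C1)C(C)(C)C(CC=C(C)C)C(=O)CC(=O)c1ccc(O[Si](C(C)C)(C(C)C)C(C)C)c(O[Si](C(C)C)(C(C)C)C(C)C)c1)C(=C)C | intermediate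
24 | dilithium dienediolate (C1/C3 dianion) of 23 | C=C(C)CC[C@H](C[C@]1(C(=O)SCC)C(=O)OCC[C@H](C1)C(C)(C)C(CC=C(C)C)=C(O[Li])C=C(O[Li])c1ccc(O[Si](C(C)C)(C(C)C)C(C)C)c(O[Si](C(C)C)(C(C)C)C(C)C)c1)C(=C)C | intermediate
25 | lithium enolate of the ring-B-closed keto-lactone (C9 ketone formed, lactone bridging C5 and C7, C2 side chain cis to the lactone carbonyl) | C=C(C)CC[C@H](C[C@@]12C[C@@H](CCOC1=O)C(C)(C)[C@@](CC=C(C)C)(C(=O)C=C(O[Li])c3ccc(O[Si](C(C)C)(C(C)C)C(C)C)c(O[Si](C(C)C)(C(C)C)C(C)C)c3)C2=O)C(=C)C | intermediate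
26 | 3-[3,4-bis(triisopropylsilyloxy)benzoyl]-4-hydroxy-7-(2-hydroxyethyl)-8,8-dimethyl-1-(3-methylbut-2-enyl)-5-[(2R)-5-methyl-2-(prop-1-en-2-yl)hex-5-enyl]bicyclo[3.3.1]non-3-ene-2,9-dione, 7-endo, configuration as in 29 | C=C(C)CC[C@H](C[C@@]12C[C@@H](CCO)C(C)(C)[C@@](CC=C(C)C)(C(=O)C(C(=O)c3ccc(O[Si](C(C)C)(C(C)C)C(C)C)c(O[Si](C(C)C)(C(C)C)C(C)C)c3)=C1O)C2=O)C(=C)C | intermediate
27 | the 7-(2-oxoethyl) analogue of 26 | C=C(C)CC[C@H](C[C@@]12C[C@@H](CC=O)C(C)(C)[C@@](CC=C(C)C)(C(=O)C(C(=O)c3ccc(O[Si](C(C)C)(C(C)C)C(C)C)c(O[Si](C(C)C)(C(C)C)C(C)C)c3)=C1O)C2=O)C(=C)C | intermediate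
28 | bis(triisopropylsilyl) ether of 29 | C=C(C)CC[C@H](C[C@@]12C[C@@H](CC=C(C)C)C(C)(C)[C@@](CC=C(C)C)(C(=O)C(C(=O)c3ccc(O[Si](C(C)C)(C(C)C)C(C)C)c(O[Si](C(C)C)(C(C)C)C(C)C)c3)=C1O)C2=O)C(=C)C | intermediate
29 | 3-(3,4-dihydroxybenzoyl)-4-hydroxy-8,8-dimethyl-1,7-bis(3-methylbut-2-enyl)-5-[(2R)-5-methyl-2-(prop-1-en-2-yl)hex-5-enyl]bicyclo[3.3.1]non-3-ene-2,9-dione, 7R, C7 prenyl syn to the C2–C4 bridge | C=C(C)CC[C@H](C[C@@]12C[C@@H](CC=C(C)C)C(C)(C)[C@@](CC=C(C)C)(C(=O)C(C(=O)c3ccc(O)c(O)c3)=C1O)C2=O)C(=C)C | target

**Step count and risks**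
Total step count: 18. Longest linear sequence: 12 steps (steps 7 to 18, from 11 and 12).

Steps most likely to fail:

Step 15. Deprotonation of the hindered C1 methine may be incomplete. The dianion may acylate on the lactone carbonyl across the ring, which leads into the C7-epimeric series. Ring B may close with the C1 configuration that cannot close ring A. The fallback separates the two bond formations and uses known Claisen chemistry, setting out from 22. KN(SiMe3)2 in THF (−78 to 0 °C) should equilibrate the ketone enolates, and only the C1 enolate can close a six-membered ring onto the thioester, giving the bridged diketo-lactone F1. LiN(SiMe3)2 followed by 10 should then aroylate the only enolisable position, the acetyl methyl group, to give the bridged keto-lactone diketone F2. KOt-Bu in THF should close ring A by Claisen acylation on the lactone, which returns to the route at 26.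

Step 13. The iodide may enter on the other face of the enolate and give the opposite configuration at the quaternary carbon. The fallback reverses the order in which the two substituents are introduced, setting out from 18. After the same transient silyl masking of the ketone, LDA and then 6 with DMPU should give the 3-alkyl lactone F3. Repeating the masking, LDA and S-ethyl carbonochloridothioate then brings the acyl group in last. The acyl group would enter on the face that the alkyl group had preferred, which inverts the outcome at the quaternary carbon and returns to the route at 22.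

Step 12. Masking of the methyl ketone may be incomplete, so that the ketone is enolised and acylated in competition with the lactone. The fallback uses an isolable protecting group, setting out from 18. 1,2-Bis(trimethylsilyloxy)ethane with catalytic TMSOTf should give the dioxolane F4. LDA and S-ethyl carbonochloridothioate should give the thioester dioxolane F5. Cs2CO3 and 6 should give the alkylated dioxolane F6. PPTS in wet acetone then frees the ketone and returns to the route at 22.

Further compounds
F1 | step 15 | ring-B-closed diketo-lactone with a C1 acetyl group (lactone bridging C5 and C7) | C=C(C)CC[C@H](C[C@@]12C[C@@H](CCOC1=O)C(C)(C)[C@@](CC=C(C)C)(C(C)=O)C2=O)C(=C)C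
F2 | step 15 | ring-B-closed keto-lactone carrying the aryl 1,3-diketone at C1 (neutral form of 25) | C=C(C)CC[C@H](C[C@@]12C[C@@H](CCOC1=O)C(C)(C)[C@@](CC=C(C)C)(C(=O)CC(=O)c3ccc(O[Si](C(C)C)(C(C)C)C(C)C)c(O[Si](C(C)C)(C(C)C)C(C)C)c3)C2=O)C(=C)C
F3 | step 13 | (5S)-5-(3-acetyl-2,6-dimethylhept-5-en-2-yl)-3-[(2R)-5-methyl-2-(prop-1-en-2-yl)hex-5-en-1-yl]oxepan-2-one, epimers at C3 | C=C(C)CC[C@H](CC1C(=O)OCC[C@H](C1)C(C)(C)C(CC=C(C)C)C(C)=O)C(=C)C
F4 | step 12 | (5S)-5-[2,6-dimethyl-3-(2-methyl-1,3-dioxolan-2-yl)hept-5-en-2-yl]oxepan-2-one | CC1(OCCO1)C(CC=C(C)C)C(C)(C)[C@H]1CCC(=O)OCC1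
F5 | step 12 | S-ethyl (5S)-5-[2,6-dimethyl-3-(2-methyl-1,3-dioxolan-2-yl)hept-5-en-2-yl]-2-oxooxepane-3-carbothioate | CC1(OCCO1)C(CC=C(C)C)C(C)(C)[C@H]1CC(C(=O)SCC)C(=O)OCC1
F6 | step 12 | dioxolane of 22 | C=C(C)CC[C@H](C[C@]1(C(=O)SCC)C(=O)OCC[C@H](C1)C(C)(C)C(CC=C(C)C)C1(C)OCCO1)C(=C)C
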